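The target is what you want, so follow one molecule of starting material: once it has gone, does it stand as target? You asked for a quick number and gave your hunch, so here is mine.

| flask | starting material | partner | second substrate | third substrate | protic impurity | temperature | remark | time |
|---|---|---|---|---|---|---|---|---|
| teal | 47 mM | 23.5 mM | 9.4 mM | 47 mM | 1.2 mM | −10 °C | run made earlier |  |
| larch | 47 mM | 23.5 mM | 9.40 mM | 47.0 mM | 2.35 mM | −10 °C |  | 2.0 h |
| birch | 47 mM | 23.5 mM | 9.40 mM | 47.0 mM | 2.35 mM | 20 °C |  | 2.0 h |
| maple | 47 mM | 23.5 mM | 9.40 mM | 47.0 mM | 2.35 mM |  | at 50 °C until 40 min, from then on at −10 °C | 2.0 h |
| oak | 47 mM | 23.5 mM | 9.40 mM | 47.0 mM | 2.35 mM | 50 °C |  | 2.0 h |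

teal run (percent of the starting material charged)

| time / min | target / % | starting material / % |
|---|---|---|
| 3.00 | 7.3 | 93.7 |
| 8.00 | 10.6 | 88.3 |
| 15.0 | 19.5 | 81.7 |
| 25.0 | 24.6 | 73.2 |

(readings scatter by 1 percentage point)

- the earlier runs do not show what temperature does; that part of a forecast is a guess
- no earlier run changes the charge of protic impurity; that part of a forecast is a guess

- the best flask by amount of target, in percent of the starting material charged; "all alike" if 1.5 percentage points covers them all (larch / birch / maple / oak / all alike)
- amount of target at the end, in percent of the starting material charged, larch
- amount of target at the end, in percent of the starting material charged, birch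
- amount of target at the end, in percent of the starting material charged, maple
- amount of target at the end, in percent of the starting material charged, oak

1. Sum the teal readings and divide the target found by the starting material lost. That gives 98.3%. Call it the kept share: of the starting material that has gone, the part standing as target. It is a reading, and each reading carries 1 percentage point.

2. Suppose each starting material takes one partner. You charged less c(partner) than c(starting material), so partner is the limiting reagent, and the allowance is 50.0% of the starting material.

3. Multiply the two: my estimate of the ceiling for target in larch is 49.1%, as long as the kept share holds. By 25.0 min teal had used 53.6% of its allowance, and larch runs 2.0 h, so I expect larch below that line.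

4. Your forecast is birch as best, with larch 41%, birch 44%, maple 41% and oak 39%. Its ground for the best flask: “At 20 °C, birch should get close to the ceiling.” Birch at 44% needs a kept share of 88.0% on the full allowance. Teal read its share at −10 °C, and any figure for 20 °C is a guess. So I name larch, the flask at the temperature where the share was read, and you name birch.

Larch gives 40.9%, birch 14.8%, maple 2.24% and oak 0.0517%, so larch is best.

    starting material + partner → target (k = 278 /M/h, Ea = 39.0 kJ/mol)
    second substrate + partner → second product (k = 54.3 /M/h, Ea = 58.0 kJ/mol)
    third substrate + partner → third product (k = 5.66 /M/h, Ea = 67.0 kJ/mol)
    starting material + target → side product (k = 35.2 /M/h, Ea = 59.0 kJ/mol)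
    second substrate + protic impurity → quenched substrate (k = 306 /M/h, Ea = 58.0 kJ/mol)
    2 partner → homo dimer (k = 12.5 /M/h, Ea = 50.0 kJ/mol)
    (constants at 20 °C)

In oak, side product, each unit counted as two starting material, stands at 82.3% after 2.00 h. At the end the kept share of larch is 83.4%, and that of oak is 0.0628%. The neighbour of oak charged with 40 mM of partner lost 100% of its starting material and kept 28.5% of that as target.

The earlier runs and the new flask are simulated with made-up constants; the scatter is artificial.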